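The route rests on cutting, on both outer rings in one operation, the ring-to-butanoyl C–C bond together with the aryl C–O bond(s) beside it. The outer rings differ: on ring A the butanoyl carbon C-1 sits between two hydroxylated carbons (C-2, C-6), so a 2-silyl-1,3-bis(triflate) acts as a twofold aryne equivalent; on ring C the butanoyl carbon C-5' sits between the methoxy carbon C-4' and the hydroxy carbon C-6', so a 3-methoxy-2-silylaryl triflate is used. Fluoride and butanoate then form two aryl ketones and three aryl C–O bonds. The precursor is a tris(benzyloxy) ring B with these two different arylmethyl arms and one free C–H for late acetylation.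

Key step: step 14

Remark: ring A is the outer ring whose bridge carbon C-5 lies between the methoxy carbon C-4 and the hydroxy carbon C-6 (C-1 butanoyl, C-2 hydroxy, C-3 methyl); ring B is the central ring; ring C is the outer ring whose bridge carbon C-1' lies between the hydroxy carbons C-2' and C-6' (C-3' methyl, C-4' methoxy, C-5' butanoyl).

Remark: on ring A the key step should give the butanoate ester on either flanking oxygen (possibly with some retained triflate); one representative isomer is written for 22, 23 and 24, and all of them converge in step 16.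

Step 1
Reactants: 1 2-methylphloroglucinol (2-methylbenzene-1,3,5-triol)
Product: 2 2,4,6-trihydroxy-3-methylbenzoic acid
Conditions: KHCO3, H2O, CO2 (1 atm), 60 °C; then HCl, 0 °C
Reagents that add atoms: potassium hydrogen carbonate, [K+].OC([O-])=O
Why: Kolbe–Schmitt carboxylation, which is facile for phloroglucinols in aqueous hydrogen carbonate; the two unsubstituted ring carbons of 1 are equivalent, so a single acid is expected.

Step 2
Reactants: 2 2,4,6-trihydroxy-3-methylbenzoic acid
Product: 3 methyl 2,6-dihydroxy-4-methoxy-3-methylbenzoate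
Conditions: Me2SO4 (2.05 equiv), K2CO3, acetone, 0 °C → rt
Reagents that add atoms: dimethyl sulfate, COS(=O)(=O)OC
Why: Chemoselective Williamson-type methylation of the carboxylate and of the 4-hydroxyl group, the most acidic phenol and the only one not hydrogen-bonded to the carbonyl group, while the two chelated ortho hydroxyl groups stay free.

Step 3
Reactants: 3 methyl 2,6-dihydroxy-4-methoxy-3-methylbenzoate
Product: 4 methyl 3-[(dimethylamino)methyl]-2,6-dihydroxy-4-methoxy-5-methylbenzoate
Conditions: CH2=NMe2+ I− (1.05 equiv), CH2Cl2, 0 °C → rt; then aq. NaHCO3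
Reagents that add atoms: dimethylmethylideneammonium iodide, C=[N+](C)C.[I-]
Why: Mannich aminomethylation with a preformed iminium salt at the only unsubstituted ring carbon (C-5, ortho to the 6-hydroxyl group), which installs an ortho-hydroxybenzylamine as a latent ortho-quinone methide.

Step 4
Reactants: 5 1,3,5-tris(benzyloxy)benzene
Product: 6 2-bromo-1,3,5-tris(benzyloxy)benzene
Conditions: NBS (1.0 equiv), CH2Cl2, −20 → 0 °C
Reagents that add atoms: N-bromosuccinimide, O=C1CCC(=O)N1Br
Why: Electrophilic aromatic bromination of a 1,3,5-trialkoxybenzene, which should stop after one bromine with one equivalent at low temperature; the bromine blocks one ring B carbon through step 11 and leaves without trace in step 12.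

Step 5
Reactants: 6 2-bromo-1,3,5-tris(benzyloxy)benzene (3 equiv); 4 methyl 3-[(dimethylamino)methyl]-2,6-dihydroxy-4-methoxy-5-methylbenzoate
Product: 7 methyl 3-{[3-bromo-2,4,6-tris(benzyloxy)phenyl]methyl}-2,6-dihydroxy-4-methoxy-5-methylbenzoate
Conditions: AcOH, 90 °C; excess 6 recovered
Reagents that add atoms: none
Why: Acid-assisted loss of dimethylamine gives the ortho-quinone methide (ortho-hydroxybenzyl cation) of ring A, which alkylates one of the two equivalent unsubstituted carbons of 6 in a Friedel–Crafts reaction, the excess of 6 holding back a second alkylation.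

Step 6
Reactants: 3 methyl 2,6-dihydroxy-4-methoxy-3-methylbenzoate
Product: 8 methyl 3-bromo-2,6-dihydroxy-4-methoxy-5-methylbenzoate
Conditions: NBS (1.0 equiv), MeCN, 0 °C
Reagents that add atoms: N-bromosuccinimide, O=C1CCC(=O)N1Br
Why: Electrophilic aromatic bromination at the only ring C–H of 3 (between the hydroxyl and methoxy carbons), which marks the later butanoyl carbon C-5' of ring C while the ester still occupies the later bridge carbon.

Step 7
Reactants: 8 methyl 3-bromo-2,6-dihydroxy-4-methoxy-5-methylbenzoate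
Product: 10 4-bromo-5-methoxy-6-methylbenzene-1,3-diol, via carboxylic acid 9 (not isolated)
Conditions: KOH, H2O/1,4-dioxane (degassed), 100 °C; then AcOH to pH 5–6, 80 °C
Reagents that add atoms: none
Why: Saponification followed by protodecarboxylation of a 2,6-dihydroxybenzoic acid (ipso protonation of the electron-rich ring, as in a β-keto acid) frees the carbon between the two hydroxyl groups for the bridge.

Step 8
Reactants: 10 4-bromo-5-methoxy-6-methylbenzene-1,3-diol
Product: 11 4-bromo-2-[(dimethylamino)methyl]-5-methoxy-6-methylbenzene-1,3-diol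
Conditions: CH2=NMe2+ I− (1.05 equiv), CH2Cl2, 0 °C → rt; then aq. NaHCO3
Reagents that add atoms: dimethylmethylideneammonium iodide, C=[N+](C)C.[I-]
Why: Mannich aminomethylation at the only unsubstituted carbon (C-2, between the two hydroxyl groups), the bromine blocking the other position that the parent resorcinol would offer.

Step 9
Reactants: 7 methyl 3-{[3-bromo-2,4,6-tris(benzyloxy)phenyl]methyl}-2,6-dihydroxy-4-methoxy-5-methylbenzoate; 11 4-bromo-2-[(dimethylamino)methyl]-5-methoxy-6-methylbenzene-1,3-diol (1.3 equiv)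
Product: 12 methyl 3-({3-bromo-5-[(3-bromo-2,6-dihydroxy-4-methoxy-5-methylphenyl)methyl]-2,4,6-tris(benzyloxy)phenyl}methyl)-2,6-dihydroxy-4-methoxy-5-methylbenzoate
Conditions: AcOH, 80 °C
Reagents that add atoms: none
Why: Friedel–Crafts alkylation by the ortho-quinone methide of 11 at the single unsubstituted carbon of ring B; every other ring carbon of 7 and 11 is substituted, so the second, different arm should be attached without statistical mixtures.

Step 10
Reactants: 12 methyl 3-({3-bromo-5-[(3-bromo-2,6-dihydroxy-4-methoxy-5-methylphenyl)methyl]-2,4,6-tris(benzyloxy)phenyl}methyl)-2,6-dihydroxy-4-methoxy-5-methylbenzoate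
Product: 14 4-({3-bromo-5-[(3-bromo-2,6-dihydroxy-4-methoxy-5-methylphenyl)methyl]-2,4,6-tris(benzyloxy)phenyl}methyl)-5-methoxy-6-methylbenzene-1,3-diol, via carboxylic acid 13 (not isolated)
Conditions: KOH, H2O/1,4-dioxane (degassed), 100 °C; then AcOH to pH 5–6, 80 °C
Reagents that add atoms: none
Why: Saponification then protodecarboxylation of the ring A 2,6-dihydroxybenzoic acid near neutral pH, which spares the acid-labile diarylmethane links; base cannot cleave the bridges because ring B carries no free hydroxyl group.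

Step 11
Reactants: 14 4-({3-bromo-5-[(3-bromo-2,6-dihydroxy-4-methoxy-5-methylphenyl)methyl]-2,4,6-tris(benzyloxy)phenyl}methyl)-5-methoxy-6-methylbenzene-1,3-diol
Product: 15 2-bromo-4-({3-bromo-5-[(3-bromo-2,6-dihydroxy-4-methoxy-5-methylphenyl)methyl]-2,4,6-tris(benzyloxy)phenyl}methyl)-5-methoxy-6-methylbenzene-1,3-diol
Conditions: NBS (1.0 equiv), THF, −78 °C
Reagents that add atoms: N-bromosuccinimide, O=C1CCC(=O)N1Br
Why: Electrophilic aromatic bromination at the only C–H left on the three core rings (ring A C-1, between its two hydroxyl groups).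

Step 12
Reactants: 15 2-bromo-4-({3-bromo-5-[(3-bromo-2,6-dihydroxy-4-methoxy-5-methylphenyl)methyl]-2,4,6-tris(benzyloxy)phenyl}methyl)-5-methoxy-6-methylbenzene-1,3-diol
Product: 18 4-[(2,4,6-tris(benzyloxy)-3-{[2,6-dihydroxy-4-methoxy-3-methyl-5-(trimethylsilyl)phenyl]methyl}phenyl)methyl]-5-methoxy-6-methyl-2-(trimethylsilyl)benzene-1,3-diol, via tetrakis(trimethylsilyl) ether 16 (not isolated), via C-silyl O-silyl phenol 17 (not isolated)
Conditions: HMDS, 80 °C, then volatiles removed; n-BuLi (3.3 equiv), THF, −78 °C; MeOH, then K2CO3 (cat.), 0 °C; pH 7 buffer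
Reagents that add atoms: hexamethyldisilazane, C[Si](C)(C)N[Si](C)(C)C
Why: Bromine–lithium exchange at all three aryl bromides is followed by a retro-Brook rearrangement (1,3 shift of silicon from oxygen to the lithiated carbon) on ring A and on ring C (from O-6', since O-4' is a methyl ether), while the ring B aryllithium has no silyl ether beside it and is protonated on quenching; mild methanolysis then frees the remaining silyl ethers.

Step 13
Reactants: 18 4-[(2,4,6-tris(benzyloxy)-3-{[2,6-dihydroxy-4-methoxy-3-methyl-5-(trimethylsilyl)phenyl]methyl}phenyl)methyl]-5-methoxy-6-methyl-2-(trimethylsilyl)benzene-1,3-diol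
Product: 19 4-[(2,4,6-tris(benzyloxy)-3-{[4-methoxy-3-methyl-2,6-bis(trifluoromethanesulfonyloxy)-5-(trimethylsilyl)phenyl]methyl}phenyl)methyl]-5-methoxy-6-methyl-2-(trimethylsilyl)-1,3-phenylene bis(trifluoromethanesulfonate)
Conditions: Tf2O (5 equiv), pyridine, CH2Cl2, −20 → 0 °C
Reagents that add atoms: trifluoromethanesulfonic anhydride, O=S(=O)(OS(=O)(=O)C(F)(F)F)C(F)(F)F
Why: O-Sulfonylation of the four phenols under basic conditions; each triflate makes its ring less electron-rich, which should guard the C–Si bonds against protodesilylation.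

Step 14
Reactants: 19 4-[(2,4,6-tris(benzyloxy)-3-{[4-methoxy-3-methyl-2,6-bis(trifluoromethanesulfonyloxy)-5-(trimethylsilyl)phenyl]methyl}phenyl)methyl]-5-methoxy-6-methyl-2-(trimethylsilyl)-1,3-phenylene bis(trifluoromethanesulfonate); 20 butanoic acid (6 equiv, as its cesium salt)
Product: 23 2-butanoyl-6-[(2,4,6-tris(benzyloxy)-3-{[3-butanoyl-2-hydroxy-4-methoxy-5-methyl-6-(trifluoromethanesulfonyloxy)phenyl]methyl}phenyl)methyl]-3-hydroxy-5-methoxy-4-methylphenyl butanoate (representative positional isomer), via bis(aryne) 21 (not isolated), via ring A butanoyloxyaryne 22 (not isolated)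
Conditions: 20 (6 equiv), Cs2CO3 (3 equiv), MeOH, rt, then dried (80 °C, vacuum); 19, CsF (5 equiv), THF (dilute), 110 °C, sealed tube; then aq. NH4Cl
Reagents that add atoms: cesium butanoate (the salt of 20, made in the flask; three butanoyl groups are taken up), [Cs+].CCCC(=O)[O-]
Why: Proposed new method: fluoride removes each trimethylsilyl group and the aryl anion expels a neighbouring triflate, giving a 3-(triflyloxy)aryne on ring A and a 3-methoxyaryne (C-5'≡C-6') on ring C; butanoate adds at the aryne carbon remote from the electronegative neighbour, and the anion on the former silyl carbon either takes the butanoyl group by a 1,3 shift from oxygen to carbon through a four-membered transition state (ring C) or first expels the second triflate and repeats the addition before the shift (ring A), so that two aryl ketones and three aryl C–O bonds are formed. The closest known reaction types are the formal insertion of arynes into the C–O bond of carboxylic acids, which gives ortho-hydroxyaryl ketones from 2-silylaryl triflates with CsF in hot THF, and the domino generation of two arynes from 2-silyl-1,3-bis(triflates); their use on fully substituted rings with an aliphatic carboxylate is untested. No ring is closed and no stereocentre is formed. The step needs oxygen to add at the distal aryne carbon, which the inductively withdrawing triflyloxy, acyloxy or methoxy group beside the triple bond should enforce over the alkyl group on the other side. It also needs acyl transfer to outrun protonation of the aryl anion, which is why the dry cesium salt is used without free acid. The triflate on O-2' of ring C has no silyl neighbour and should pass through as a spectator, and a ring A anion that shifts its acyl group before losing the second triflate gives a 3-(triflyloxy) ketone that still converges in step 16.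

Step 15
Reactants: 23 2-butanoyl-6-[(2,4,6-tris(benzyloxy)-3-{[3-butanoyl-2-hydroxy-4-methoxy-5-methyl-6-(trifluoromethanesulfonyloxy)phenyl]methyl}phenyl)methyl]-3-hydroxy-5-methoxy-4-methylphenyl butanoate
Product: 24 2-butanoyl-6-[(3-acetyl-2,4,6-tris(benzyloxy)-5-{[3-butanoyl-2-hydroxy-4-methoxy-5-methyl-6-(trifluoromethanesulfonyloxy)phenyl]methyl}phenyl)methyl]-3-hydroxy-5-methoxy-4-methylphenyl butanoate (representative positional isomer)
Conditions: AcOH, (CF3CO)2O, H3PO4 (cat.), CH2Cl2, 0 °C → rt
Reagents that add atoms: acetic acid, CC(=O)O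
Why: Friedel–Crafts acylation by acetyl trifluoroacetate at the only unsubstituted carbon of the electron-rich ring B (between two benzyloxy groups); both outer rings are fully substituted and deactivated by acyl and sulfonyl groups, and the absence of a strong Lewis acid should spare the benzyl ethers, the aryl butanoate and the aryl triflate.

Step 16
Reactants: 24 2-butanoyl-6-[(3-acetyl-2,4,6-tris(benzyloxy)-5-{[3-butanoyl-2-hydroxy-4-methoxy-5-methyl-6-(trifluoromethanesulfonyloxy)phenyl]methyl}phenyl)methyl]-3-hydroxy-5-methoxy-4-methylphenyl butanoate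
Product: 25 1-{3-[(3-acetyl-2,4,6-tris(benzyloxy)-5-{[3-butanoyl-2,6-dihydroxy-4-methoxy-5-methylphenyl]methyl}phenyl)methyl]-2,6-dihydroxy-4-methoxy-5-methylphenyl}butan-1-one
Conditions: Et4NOH (aq., 6 equiv), 1,4-dioxane, rt → 40 °C; then 1 M HCl
Reagents that add atoms: none
Why: Hydroxide cleaves the aryl butanoate by attack at carbon (saponification) and the aryl triflate by attack at sulfur, eased by the para butanoyl group, together with any phenol O-acetate, so that all positional isomers converge on one compound; the fully O-benzylated ring B rules out base-induced scrambling of the methylene bridges.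

Step 17
Reactants: 25 1-{3-[(3-acetyl-2,4,6-tris(benzyloxy)-5-{[3-butanoyl-2,6-dihydroxy-4-methoxy-5-methylphenyl]methyl}phenyl)methyl]-2,6-dihydroxy-4-methoxy-5-methylphenyl}butan-1-one
Product: 26 1-{3-[(3-acetyl-5-{[3-butanoyl-2,6-dihydroxy-4-methoxy-5-methylphenyl]methyl}-2,4,6-trihydroxyphenyl)methyl]-2,6-dihydroxy-4-methoxy-5-methylphenyl}butan-1-one (target, CNP0184345.0)
Conditions: H2 (1 atm), Pd/C (10 wt %), EtOAc/MeOH, rt
Reagents that add atoms: none
Why: Hydrogenolysis of the three benzyl ethers under neutral conditions; the hydrogen-bonded ortho-hydroxyaryl ketones and the diarylmethane links are expected to be inert.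

Compound list
1 | 2-methylphloroglucinol (2-methylbenzene-1,3,5-triol) | Cc1c(O)cc(O)cc1O | starting material
2 | 2,4,6-trihydroxy-3-methylbenzoic acid | Cc1c(O)cc(O)c(C(=O)O)c1O | intermediate
3 | methyl 2,6-dihydroxy-4-methoxy-3-methylbenzoate | COC(=O)c1c(O)cc(OC)c(C)c1O | intermediate
4 | methyl 3-[(dimethylamino)methyl]-2,6-dihydroxy-4-methoxy-5-methylbenzoate | COC(=O)c1c(O)c(C)c(OC)c(CN(C)C)c1O | intermediate
5 | 1,3,5-tris(benzyloxy)benzene | c1ccc(COc2cc(OCc3ccccc3)cc(OCc3ccccc3)c2)cc1 | starting material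
6 | 2-bromo-1,3,5-tris(benzyloxy)benzene | Brc1c(OCc2ccccc2)cc(OCc2ccccc2)cc1OCc1ccccc1 | intermediate
7 | methyl 3-{[3-bromo-2,4,6-tris(benzyloxy)phenyl]methyl}-2,6-dihydroxy-4-methoxy-5-methylbenzoate | COC(=O)c1c(O)c(C)c(OC)c(Cc2c(OCc3ccccc3)cc(OCc3ccccc3)c(Br)c2OCc2ccccc2)c1O | intermediate
8 | methyl 3-bromo-2,6-dihydroxy-4-methoxy-5-methylbenzoate | COC(=O)c1c(O)c(C)c(OC)c(Br)c1O | intermediate
9 | 3-bromo-2,6-dihydroxy-4-methoxy-5-methylbenzoic acid (not isolated) | OC(=O)c1c(O)c(C)c(OC)c(Br)c1O | intermediate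
10 | 4-bromo-5-methoxy-6-methylbenzene-1,3-diol | COc1c(C)c(O)cc(O)c1Br | intermediate
11 | 4-bromo-2-[(dimethylamino)methyl]-5-methoxy-6-methylbenzene-1,3-diol | CN(C)Cc1c(O)c(C)c(OC)c(Br)c1O | intermediate
12 | methyl 3-({3-bromo-5-[(3-bromo-2,6-dihydroxy-4-methoxy-5-methylphenyl)methyl]-2,4,6-tris(benzyloxy)phenyl}methyl)-2,6-dihydroxy-4-methoxy-5-methylbenzoate | COC(=O)c1c(O)c(C)c(OC)c(Cc2c(OCc3ccccc3)c(Cc3c(O)c(C)c(OC)c(Br)c3O)c(OCc3ccccc3)c(Br)c2OCc2ccccc2)c1O | intermediate
13 | 3-({3-bromo-5-[(3-bromo-2,6-dihydroxy-4-methoxy-5-methylphenyl)methyl]-2,4,6-tris(benzyloxy)phenyl}methyl)-2,6-dihydroxy-4-methoxy-5-methylbenzoic acid (not isolated) | OC(=O)c1c(O)c(C)c(OC)c(Cc2c(OCc3ccccc3)c(Cc3c(O)c(C)c(OC)c(Br)c3O)c(OCc3ccccc3)c(Br)c2OCc2ccccc2)c1O | intermediate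
14 | 4-({3-bromo-5-[(3-bromo-2,6-dihydroxy-4-methoxy-5-methylphenyl)methyl]-2,4,6-tris(benzyloxy)phenyl}methyl)-5-methoxy-6-methylbenzene-1,3-diol | COc1c(C)c(O)cc(O)c1Cc1c(OCc2ccccc2)c(Cc2c(O)c(C)c(OC)c(Br)c2O)c(OCc2ccccc2)c(Br)c1OCc1ccccc1 | intermediate
15 | 2-bromo-4-({3-bromo-5-[(3-bromo-2,6-dihydroxy-4-methoxy-5-methylphenyl)methyl]-2,4,6-tris(benzyloxy)phenyl}methyl)-5-methoxy-6-methylbenzene-1,3-diol | COc1c(C)c(O)c(Br)c(O)c1Cc1c(OCc2ccccc2)c(Cc2c(O)c(C)c(OC)c(Br)c2O)c(OCc2ccccc2)c(Br)c1OCc1ccccc1 | intermediate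
16 | tetrakis(trimethylsilyl) ether of 15 (not isolated) | COc1c(C)c(O[Si](C)(C)C)c(Br)c(O[Si](C)(C)C)c1Cc1c(OCc2ccccc2)c(Cc2c(O[Si](C)(C)C)c(C)c(OC)c(Br)c2O[Si](C)(C)C)c(OCc2ccccc2)c(Br)c1OCc1ccccc1 | intermediate
17 | retro-Brook product after protonation: ring A with C-1 SiMe3, one OSiMe3 and one OH; ring C with C-5' SiMe3, O-6' H and O-2' SiMe3; ring B C–H (not isolated; representative positional isomer) | COc1c(C)c(O[Si](C)(C)C)c([Si](C)(C)C)c(O)c1Cc1c(OCc2ccccc2)c(Cc2c(O[Si](C)(C)C)c(C)c(OC)c([Si](C)(C)C)c2O)c(OCc2ccccc2)cc1OCc1ccccc1 | intermediate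
18 | 4-[(2,4,6-tris(benzyloxy)-3-{[2,6-dihydroxy-4-methoxy-3-methyl-5-(trimethylsilyl)phenyl]methyl}phenyl)methyl]-5-methoxy-6-methyl-2-(trimethylsilyl)benzene-1,3-diol | COc1c(C)c(O)c([Si](C)(C)C)c(O)c1Cc1c(OCc2ccccc2)c(Cc2c(O)c(C)c(OC)c([Si](C)(C)C)c2O)c(OCc2ccccc2)cc1OCc1ccccc1 | intermediate
19 | 4-[(2,4,6-tris(benzyloxy)-3-{[4-methoxy-3-methyl-2,6-bis(trifluoromethanesulfonyloxy)-5-(trimethylsilyl)phenyl]methyl}phenyl)methyl]-5-methoxy-6-methyl-2-(trimethylsilyl)-1,3-phenylene bis(trifluoromethanesulfonate) | COc1c(C)c(OS(=O)(=O)C(F)(F)F)c([Si](C)(C)C)c(OS(=O)(=O)C(F)(F)F)c1Cc1c(OCc2ccccc2)c(Cc2c(OS(=O)(=O)C(F)(F)F)c(C)c(OC)c([Si](C)(C)C)c2OS(=O)(=O)C(F)(F)F)c(OCc2ccccc2)cc1OCc1ccccc1 | intermediate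
20 | butanoic acid | CCCC(=O)O | starting material
21 | bis(aryne): ring A as 3-(triflyloxy)aryne, ring C as 3-methoxyaryne with the O-2' triflate retained (not isolated; representative) | COC1=C(C)C#CC(OS(=O)(=O)C(F)(F)F)=C1Cc1c(OCc2ccccc2)c(CC2=C(OS(=O)(=O)C(F)(F)F)C(C)=C(OC)C#C2)c(OCc2ccccc2)cc1OCc1ccccc1 | intermediate
22 | ring A as 3-(butanoyloxy)aryne after the first butanoate addition and loss of the second triflate, ring C already the 5'-butanoyl-6'-hydroxy ketone (not isolated; representative) | COC1=C(Cc2c(OCc3ccccc3)c(Cc3c(OS(=O)(=O)C(F)(F)F)c(C)c(OC)c(C(=O)CCC)c3O)c(OCc3ccccc3)cc2OCc2ccccc2)C#CC(OC(=O)CCC)=C1C | intermediate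
23 | 2-butanoyl-6-[(2,4,6-tris(benzyloxy)-3-{[3-butanoyl-2-hydroxy-4-methoxy-5-methyl-6-(trifluoromethanesulfonyloxy)phenyl]methyl}phenyl)methyl]-3-hydroxy-5-methoxy-4-methylphenyl butanoate (representative positional isomer) | COc1c(C)c(O)c(C(=O)CCC)c(OC(=O)CCC)c1Cc1c(OCc2ccccc2)c(Cc2c(OS(=O)(=O)C(F)(F)F)c(C)c(OC)c(C(=O)CCC)c2O)c(OCc2ccccc2)cc1OCc1ccccc1 | intermediate
24 | 2-butanoyl-6-[(3-acetyl-2,4,6-tris(benzyloxy)-5-{[3-butanoyl-2-hydroxy-4-methoxy-5-methyl-6-(trifluoromethanesulfonyloxy)phenyl]methyl}phenyl)methyl]-3-hydroxy-5-methoxy-4-methylphenyl butanoate (representative positional isomer) | COc1c(C)c(O)c(C(=O)CCC)c(OC(=O)CCC)c1Cc1c(OCc2ccccc2)c(Cc2c(OS(=O)(=O)C(F)(F)F)c(C)c(OC)c(C(=O)CCC)c2O)c(OCc2ccccc2)c(C(C)=O)c1OCc1ccccc1 | intermediate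
25 | 1-{3-[(3-acetyl-2,4,6-tris(benzyloxy)-5-{[3-butanoyl-2,6-dihydroxy-4-methoxy-5-methylphenyl]methyl}phenyl)methyl]-2,6-dihydroxy-4-methoxy-5-methylphenyl}butan-1-one | COc1c(C)c(O)c(C(=O)CCC)c(O)c1Cc1c(OCc2ccccc2)c(Cc2c(O)c(C)c(OC)c(C(=O)CCC)c2O)c(OCc2ccccc2)c(C(C)=O)c1OCc1ccccc1 | intermediate
26 | 1-{3-[(3-acetyl-5-{[3-butanoyl-2,6-dihydroxy-4-methoxy-5-methylphenyl]methyl}-2,4,6-trihydroxyphenyl)methyl]-2,6-dihydroxy-4-methoxy-5-methylphenyl}butan-1-one (CNP0184345.0; achiral) | CCCC(=O)c1c(O)c(C)c(OC)c(Cc2c(O)c(Cc3c(O)c(C)c(OC)c(C(=O)CCC)c3O)c(O)c(C(C)=O)c2O)c1O | target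

Total step count: 17.
Longest linear sequence: 14 steps (steps 1, 2, 6–17); the ring A branch (step 3) and the ring B branch (step 4) join at step 5, and the product of step 5 joins the ring C branch at step 9.

Steps most likely to fail

Step 14 (proposed new method). The aryl anion on C-1 or C-5' may be protonated before it takes the acyl group, which would leave aryl butanoates without the ketone. An aryne may also be captured by a neighbouring benzyloxy oxygen of ring B through a six-membered transition state, butanoate may add at the proximal aryne carbon, or the spectator triflate may be cleaved early to a phenoxide that arylates. The fallback forms the same C–C bonds by a known anionic Fries rearrangement and sets out from 15. Esterification of its four phenols with butanoic anhydride (pyridine, DMAP, CH2Cl2) should give the tetrabutanoate F1. Threefold bromine–lithium exchange with t-BuLi (THF/Et2O, −100 → −78 °C) should place an aryllithium on C-1 of ring A and on C-5' of ring C, each beside a butanoate. The 1,3 shift of the acyl group from oxygen to the lithiated carbon, with protonation of the ring B aryllithium on quenching, should then give the diketone butanoate F2. Acetylation under the conditions of step 15 should give the acetyl compound F3, and hydrolysis under the conditions of step 16 returns to the route at 25.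

Step 9. Attack by the hindered ring B carbon, which lies between two benzyloxy groups, may be slow. Acid may then exchange arylmethyl groups between rings or remove the ring C bromine by ipso protonation. The fallback reverses the polarity of the bond formation and sets out from 7. Vilsmeier–Haack formylation (POCl3, DMF, then H2O) at the one free carbon of ring B should give the aldehyde F4, and NaBH4 in THF/MeOH should give the benzylic alcohol F5. Acid-catalysed Friedel–Crafts benzylation (TsOH·H2O, MeCN/CH2Cl2, 0 °C) of 10 at its only free carbon, between the two hydroxyl groups, by the trialkoxy-stabilised cation of F5 returns to the route at 12.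

Step 15. Electrophilic attack at a carbon shielded by two benzyloxy groups may be slow, so that acid-induced loss of benzyl ethers or transfer of a butanoyl group competes. The fallback moves the acetylation to the end, onto the free phloroglucinol ring, and sets out from 23. Hydrolysis with Et4NOH as in step 16 should give the tris(benzyl ether) diketone F6, and hydrogenolysis (H2, Pd/C, EtOAc/MeOH) should give the heptaphenol F7, whose only aromatic C–H is on ring B. Friedel–Crafts acetylation with Ac2O and BF3·OEt2, followed by mild methanolysis of any O-acetate (K2CO3, MeOH), returns to the route at 26.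

Further compounds
F1 | step 14 | 2-bromo-4-({3-bromo-5-[(3-bromo-2,6-bis(butanoyloxy)-4-methoxy-5-methylphenyl)methyl]-2,4,6-tris(benzyloxy)phenyl}methyl)-5-methoxy-6-methyl-1,3-phenylene dibutanoate | COc1c(C)c(OC(=O)CCC)c(Br)c(OC(=O)CCC)c1Cc1c(OCc2ccccc2)c(Cc2c(OC(=O)CCC)c(C)c(OC)c(Br)c2OC(=O)CCC)c(OCc2ccccc2)c(Br)c1OCc1ccccc1
F2 | step 14 | 2-butanoyl-6-[(2,4,6-tris(benzyloxy)-3-{[3-butanoyl-6-(butanoyloxy)-2-hydroxy-4-methoxy-5-methylphenyl]methyl}phenyl)methyl]-3-hydroxy-5-methoxy-4-methylphenyl butanoate (representative positional isomer) | COc1c(C)c(O)c(C(=O)CCC)c(OC(=O)CCC)c1Cc1c(OCc2ccccc2)c(Cc2c(OC(=O)CCC)c(C)c(OC)c(C(=O)CCC)c2O)c(OCc2ccccc2)cc1OCc1ccccc1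
F3 | step 14 | 2-butanoyl-6-[(3-acetyl-2,4,6-tris(benzyloxy)-5-{[3-butanoyl-6-(butanoyloxy)-2-hydroxy-4-methoxy-5-methylphenyl]methyl}phenyl)methyl]-3-hydroxy-5-methoxy-4-methylphenyl butanoate (representative positional isomer) | COc1c(C)c(O)c(C(=O)CCC)c(OC(=O)CCC)c1Cc1c(OCc2ccccc2)c(Cc2c(OC(=O)CCC)c(C)c(OC)c(C(=O)CCC)c2O)c(OCc2ccccc2)c(C(C)=O)c1OCc1ccccc1
F4 | step 9 | methyl 3-{[3-bromo-5-formyl-2,4,6-tris(benzyloxy)phenyl]methyl}-2,6-dihydroxy-4-methoxy-5-methylbenzoate | COC(=O)c1c(O)c(C)c(OC)c(Cc2c(OCc3ccccc3)c(C=O)c(OCc3ccccc3)c(Br)c2OCc2ccccc2)c1O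
F5 | step 9 | methyl 3-{[3-bromo-5-(hydroxymethyl)-2,4,6-tris(benzyloxy)phenyl]methyl}-2,6-dihydroxy-4-methoxy-5-methylbenzoate | COC(=O)c1c(O)c(C)c(OC)c(Cc2c(OCc3ccccc3)c(CO)c(OCc3ccccc3)c(Br)c2OCc2ccccc2)c1O
F6 | step 15 | 1-{3-[(2,4,6-tris(benzyloxy)-3-{[3-butanoyl-2,6-dihydroxy-4-methoxy-5-methylphenyl]methyl}phenyl)methyl]-2,6-dihydroxy-4-methoxy-5-methylphenyl}butan-1-one | COc1c(C)c(O)c(C(=O)CCC)c(O)c1Cc1c(OCc2ccccc2)c(Cc2c(O)c(C)c(OC)c(C(=O)CCC)c2O)c(OCc2ccccc2)cc1OCc1ccccc1
F7 | step 15 | 1-{3-[(3-{[3-butanoyl-2,6-dihydroxy-4-methoxy-5-methylphenyl]methyl}-2,4,6-trihydroxyphenyl)methyl]-2,6-dihydroxy-4-methoxy-5-methylphenyl}butan-1-one | COc1c(C)c(O)c(C(=O)CCC)c(O)c1Cc1c(O)c(Cc2c(O)c(C)c(OC)c(C(=O)CCC)c2O)c(O)cc1O
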